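**Plan**
Num­bering used throughout (daucane): C1 = methyl-bearing ring-fusion carbon, C2/C3 = ring CH2, C4 = C(OH)iPr, C5 = ring-fusion CH, C6 = CH–OBz, C7=C8(CH3), C9 = C=O, C10 = CH–OH; β = face of the C1 methyl.
Retrosynthesis: cut the C6 ester; take C6–O/C9=O back to a C6=C7–C8=C9 diene (minus O2) and C10–OH back to C10=O; cut C3–C4 of the cyclopentane; cut C5–C4 and C1–C2, leaving 3,7-dimethylcyclohepta-2,6-dienone.
Forward: the seven-membered ring is bought; one conjugate addition/enolate allylation places the two arms on C5 and C1; the cyclopentane is closed last by joining C3 (iodoethyl arm on C1) to C4 (isopropyl ketone on C5); the enone is then reworked.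
Enabling feature: in ring C1–C2–C3–C4–C5 the carbinol C4 (OH, iPr) is a latent ketone carbon and C3 is a plain CH2, so the ring can close at C3–C4, a bond that touches neither fusion atom; the trans C1/C5 relationship set on the cycloheptenone becomes the trans ring fusion unchanged.
Stereochemistry: C5 from a ligand-controlled Cu-catalysed conjugate addition; C1 by anti enolate allylation; C4 in the ring closure; C10 by hydride delivery anti to the angular methyl; C6 by α-face addition of singlet oxygen.

Key step: step 7

Assumption: 3-methylcyclohept-2-en-1-one and 3-methylbut-1-yne are taken as catalogue chemicals, and the ligand antipode in step 3 is the one that gives the 6S adduct.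

Step 1
Reactants: 1 3-methylcyclohept-2-en-1-one
Product: 2 3,7-dimethylcyclohept-2-en-1-one (racemic)
Conditions: LDA, THF, −78 °C; MeI, −78 → 0 °C
Reagents that add atoms: iodomethane, CI
Why: Kinetic deprotonation with LDA occurs at the α′ carbon of the enone and the lithium enolate is C-methylated (enolate alkylation); the new stereocentre is racemic and is removed in step 2.

Step 2
Reactants: 2 3,7-dimethylcyclohept-2-en-1-one
Product: 4 3,7-dimethylcyclohepta-2,6-dien-1-one, via silyl dienol ether 3 (not isolated)
Conditions: LDA, TMSCl, THF, −78 °C; then Pd(OAc)2, MeCN, rt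
Reagents that add atoms: none
Why: Saegusa–Ito oxidation: LDA removes the remaining α′ hydrogen, the cross-conjugated silyl dienol ether is palladated at carbon, and β-hydride elimination towards the ring CH2 gives the second (α-methyl) enone; no stereocentre is present.

Step 3
Reactants: 4 3,7-dimethylcyclohepta-2,6-dien-1-one, 5 3-methylbut-1-yne
Product: 7 (6S,7S)-3,7-dimethyl-6-(3-methylbut-1-en-2-yl)-7-(prop-2-en-1-yl)cyclohept-2-en-1-one, via aluminium enolate 6 (not isolated)
Conditions: 5, DIBAL-H, Ni(dppp)Cl2 (3 mol %), THF, 0 °C → rt; then 4, CuTC (5 mol %), chiral phosphoramidite (10 mol %), Et2O, −30 °C; then allyl acetate, Pd(PPh3)4 (5 mol %), THF, 0 °C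
Reagents that add atoms: allyl acetate, CC(=O)OCC=C
Why: Nickel-catalysed α-selective hydroalumination gives the 1,1-disubstituted alkenylalane, the copper-catalysed enantioselective conjugate addition transfers it to the only β-CH enone terminus (ring C6 = C5; the β-methyl terminus would have to form a quaternary centre and reacts far more slowly) with the ligand fixing this stereocentre, and the Tsuji–Trost allylation of the aluminium enolate occurs anti to the new alkenyl group, setting the quaternary carbon with allyl trans to alkenyl.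

Step 4
Reactants: 7 (6S,7S)-3,7-dimethyl-6-(3-methylbut-1-en-2-yl)-7-(prop-2-en-1-yl)cyclohept-2-en-1-one
Product: 8 (6R,7S)-3,7-dimethyl-6-(2-methylpropanoyl)-7-(2-oxoethyl)cyclohept-2-en-1-one
Conditions: O3, CH2Cl2–MeOH, Sudan red 7B, −78 °C; then Me2S, −78 °C → rt
Reagents that add atoms: ozone, [O-][O+]=O
Why: Ozonolysis with reductive work-up cleaves the two electron-rich terminal alkenes much faster than the electron-poor trisubstituted enone double bond (end point by indicator dye), and no stereocentre is touched.

Step 5
Reactants: 8 (6R,7S)-3,7-dimethyl-6-(2-methylpropanoyl)-7-(2-oxoethyl)cyclohept-2-en-1-one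
Product: 9 (6R,7S)-7-(2-hydroxyethyl)-3,7-dimethyl-6-(2-methylpropanoyl)cyclohept-2-en-1-one
Conditions: NaBH4 (0.3 equiv), MeOH–CH2Cl2, −78 °C
Reagents that add atoms: none
Why: Chemoselective borohydride reduction: at −78 °C the aldehyde is reduced far faster than the hindered isopropyl ketone and the conjugated ketone, and the mild conditions should leave the epimerisable centre next to the ketone untouched.

Step 6
Reactants: 9 (6R,7S)-7-(2-hydroxyethyl)-3,7-dimethyl-6-(2-methylpropanoyl)cyclohept-2-en-1-one
Product: 10 (6R,7S)-7-(2-iodoethyl)-3,7-dimethyl-6-(2-methylpropanoyl)cyclohept-2-en-1-one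
Conditions: PPh3, I2, imidazole, CH2Cl2, 0 °C
Reagents that add atoms: iodine, II
Why: Appel-type iodination replaces the primary hydroxyl by iodide through SN2 displacement of the oxyphosphonium group under near-neutral conditions; no stereocentre is involved.

Step 7
Reactants: 10 (6R,7S)-7-(2-iodoethyl)-3,7-dimethyl-6-(2-methylpropanoyl)cyclohept-2-en-1-one
Product: 11 (3R,3aR,8aS)-3-hydroxy-6,8a-dimethyl-3-(propan-2-yl)-2,3,3a,4,5,8a-hexahydroazulen-8(1H)-one (trans-fused 4β-hydroxydauc-8-en-10-one)
Conditions: SmI2 (2.5 equiv), NiI2 (2 mol %), THF, 0 °C; aq. NH4Cl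
Reagents that add atoms: none
Why: Nickel(0) formed in situ inserts into the primary C–I bond and SmI2 converts the alkyl group into an alkylsamarium(III) species, which adds intramolecularly to the isopropyl ketone on the neighbouring ring carbon to give the samarium alkoxide of the tertiary carbinol. The closest known reaction type is the samarium diiodide-promoted intramolecular Barbier cyclisation of ω-iodo ketones to cycloalkanols. The cyclopentane closes in a 5-exo-trig mode (C3 onto the carbonyl carbon C4, the C=O being exocyclic to the new ring), and because the new bond joins two non-fusion atoms the trans C1/C5 relationship from step 3 becomes the trans ring fusion. The only new stereocentre, C4, is controlled by torsional strain at the adjacent C5: in the transition state the carbonyl oxygen eclipses the C5–C6 bond and the bulky isopropyl group lies on the side of H-5, which places the hydroxyl cis to C6 and to the C1 methyl. The step needs chemoselectivity for the iodide over the enone and for the C4 carbonyl over the C10 carbonyl; SmI2 in THF without HMPA should be too weak a reductant for the hindered β,β-disubstituted enone on the time scale of the nickel-catalysed iodide activation, and attack on C10 would need a four-membered ring.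

Step 8
Reactants: 11 (3R,3aR,8aS)-3-hydroxy-6,8a-dimethyl-3-(propan-2-yl)-2,3,3a,4,5,8a-hexahydroazulen-8(1H)-one
Product: 12 (3R,3aR,8aS)-3-hydroxy-6,8a-dimethyl-3-(propan-2-yl)-2,3,3a,8a-tetrahydroazulen-8(1H)-one (4β-hydroxydauca-6,8-dien-10-one)
Conditions: chloranil, t-BuOH, reflux
Reagents that add atoms: none
Why: Quinone dehydrogenation of an enone to the linear dienone through its dienol (the reaction type that turns Δ4-3-keto steroids into Δ4,6-dienones); the α′ carbon is quaternary, so only the γ,δ positions can be dehydrogenated, and the stereocentres are not affected.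

Step 9
Reactants: 12 (3R,3aR,8aS)-3-hydroxy-6,8a-dimethyl-3-(propan-2-yl)-2,3,3a,8a-tetrahydroazulen-8(1H)-one
Product: 13 (3R,3aR,8S,8aS)-6,8a-dimethyl-3-(propan-2-yl)-1,2,3,3a,8,8a-hexahydroazulene-3,8-diol (dauca-6,8-diene-4β,10β-diol)
Conditions: NaBH4, CeCl3·7H2O, MeOH, −78 °C
Reagents that add atoms: none
Why: Luche reduction gives 1,2-reduction of the dienone, and hydride enters the carbonyl from the face opposite to the pseudo-axial methyl on the neighbouring quaternary carbon, which sets the C10 hydroxyl cis to that methyl (β, equatorial).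

Step 10
Reactants: 13 (3R,3aR,8S,8aS)-6,8a-dimethyl-3-(propan-2-yl)-1,2,3,3a,8,8a-hexahydroazulene-3,8-diol
Product: 14 6α,9α-epidioxydauc-7-ene-4β,10β-diol (endoperoxide, O–O bridge on the face opposite to the C1 methyl)
Conditions: O2, rose bengal, visible light, MeOH, −20 °C
Reagents that add atoms: dioxygen, O=O
Why: [4+2] cycloaddition of singlet oxygen to the cisoid ring diene; both diene termini (C6 and C9) are 1,3-related to the axial C1 methyl, so oxygen adds from the opposite (α) face and fixes the C6–O bond, while methanol suppresses hydroxyl-directed delivery.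

Step 11
Reactants: 14 6α,9α-epidioxydauc-7-ene-4β,10β-diol
Product: 15 (3R,3aS,4S,8R,8aS)-3,4,8-trihydroxy-6,8a-dimethyl-3-(propan-2-yl)-2,3,3a,4,8,8a-hexahydroazulen-7(1H)-one (4β,6α,10β-trihydroxydauc-7-en-9-one)
Conditions: Et3N, CH2Cl2, 0 °C → rt
Reagents that add atoms: none
Why: Kornblum–DeLaMare rearrangement: triethylamine removes the peroxide methine hydrogen at C9, which is acidified by the neighbouring C10 oxygen and is less hindered than H-6 next to the ring-fusion carbon; the O–O bond breaks, C9 becomes the ketone and the C6 oxygen stays as the hydroxyl with its configuration unchanged.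

Step 12
Reactants: 15 (3R,3aS,4S,8R,8aS)-3,4,8-trihydroxy-6,8a-dimethyl-3-(propan-2-yl)-2,3,3a,4,8,8a-hexahydroazulen-7(1H)-one
Product: 16 [(3R,3aS,4S,8R,8aS)-3,8-dihydroxy-6,8a-dimethyl-7-oxo-3-(propan-2-yl)-1,2,3,3a,4,7,8,8a-octahydroazulen-4-yl] benzoate
Conditions: BzCl (1.05 equiv), pyridine, CH2Cl2, −20 → 0 °C
Reagents that add atoms: benzoyl chloride, O=C(Cl)c1ccccc1
Why: Acylation should take place at the allylic secondary C6 hydroxyl, because the C10 hydroxyl is neopentyl-like and hydrogen-bonded to the ketone and the C4 hydroxyl is tertiary; the configuration at C6 is retained.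

**Compound list**
1 | 3-methylcyclohept-2-en-1-one | CC1=CC(=O)CCCC1 | starting material
2 | 3,7-dimethylcyclohept-2-en-1-one (racemic) | CC1=CC(=O)C(C)CCC1 | intermediate
3 | [(2,6-dimethylcyclohepta-1,6-dien-1-yl)oxy]trimethylsilane | CC1=CC(O[Si](C)(C)C)=C(C)CCC1 | intermediate
4 | 3,7-dimethylcyclohepta-2,6-dien-1-one | CC1=CC(=O)C(C)=CCC1 | intermediate
5 | 3-methylbut-1-yne | CC(C)C#C | starting material
6 | diisobutyl{[(3S)-2,6-dimethyl-3-(3-methylbut-1-en-2-yl)cyclohepta-1,6-dien-1-yl]oxy}alumane | CC=1CC[C@@H](C(=C)C(C)C)C(C)=C(O[Al](CC(C)C)CC(C)C)C=1 | intermediate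
7 | (6S,7S)-3,7-dimethyl-6-(3-methylbut-1-en-2-yl)-7-(prop-2-en-1-yl)cyclohept-2-en-1-one (alkenyl and allyl trans) | CC=1CC[C@@H](C(=C)C(C)C)[C@](C)(CC=C)C(=O)C=1 | intermediate
8 | (6R,7S)-3,7-dimethyl-6-(2-methylpropanoyl)-7-(2-oxoethyl)cyclohept-2-en-1-one | CC=1CC[C@@H](C(=O)C(C)C)[C@](C)(CC=O)C(=O)C=1 | intermediate
9 | (6R,7S)-7-(2-hydroxyethyl)-3,7-dimethyl-6-(2-methylpropanoyl)cyclohept-2-en-1-one | CC=1CC[C@@H](C(=O)C(C)C)[C@](C)(CCO)C(=O)C=1 | intermediate
10 | (6R,7S)-7-(2-iodoethyl)-3,7-dimethyl-6-(2-methylpropanoyl)cyclohept-2-en-1-one | CC=1CC[C@@H](C(=O)C(C)C)[C@](C)(CCI)C(=O)C=1 | intermediate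
11 | (3R,3aR,8aS)-3-hydroxy-6,8a-dimethyl-3-(propan-2-yl)-2,3,3a,4,5,8a-hexahydroazulen-8(1H)-one | CC=1CC[C@@H]2[C@](C)(CC[C@@]2(O)C(C)C)C(=O)C=1 | intermediate
12 | (3R,3aR,8aS)-3-hydroxy-6,8a-dimethyl-3-(propan-2-yl)-2,3,3a,8a-tetrahydroazulen-8(1H)-one | CC=1C=C[C@@H]2[C@](C)(CC[C@@]2(O)C(C)C)C(=O)C=1 | intermediate
13 | (3R,3aR,8S,8aS)-6,8a-dimethyl-3-(propan-2-yl)-1,2,3,3a,8,8a-hexahydroazulene-3,8-diol | CC=1C=C[C@@H]2[C@](C)(CC[C@@]2(O)C(C)C)[C@@H](O)C=1 | intermediate
14 | 6α,9α-epidioxydauc-7-ene-4β,10β-diol | CC1=C[C@@H]2OO[C@H]1[C@H](O)[C@@]3(C)CC[C@@](O)(C(C)C)[C@H]23 | intermediate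
15 | (3R,3aS,4S,8R,8aS)-3,4,8-trihydroxy-6,8a-dimethyl-3-(propan-2-yl)-2,3,3a,4,8,8a-hexahydroazulen-7(1H)-one | CC1=C[C@H](O)[C@@H]2[C@](C)(CC[C@@]2(O)C(C)C)[C@@H](O)C1=O | intermediate
16 | [(3R,3aS,4S,8R,8aS)-3,8-dihydroxy-6,8a-dimethyl-7-oxo-3-(propan-2-yl)-1,2,3,3a,4,7,8,8a-octahydroazulen-4-yl] benzoate | CC1=C[C@H](OC(=O)c2ccccc2)[C@@H]2[C@](C)(CC[C@@]2(O)C(C)C)[C@@H](O)C1=O | target

Total steps: 12. Longest linear sequence: 12 steps (1 → 16).

**Steps most likely to fail**

Step 3. What may go wrong: slow turnover or poor enantioface discrimination when the chiral copper catalyst meets the α-methylated cross-conjugated dienone, or loss of trans selectivity in the enolate allylation. Fallback: setting out from 4, the conjugate addition/allylation is run without asymmetric induction (alkenylalane from 5, CuTC/PPh3, then allyl acetate/Pd(PPh3)4). This gives 7 as a racemate together with its mirror image, the (6R,7R)-enantiomer of 7 F1. The enantiomers are separated by preparative chromatography on a chiral stationary phase, and the route is rejoined at 7.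

Step 7. What may go wrong: competing single-electron reduction of the enone, or samarium chelation to the C10 carbonyl that erodes the facial preference at C4. Fallback: setting out from 10, the electron-transfer reagent is replaced by a polar anionic cyclisation. Iodine–lithium exchange with t-BuLi (2.1 equiv, Et2O–pentane, −100 °C) gives the primary alkyllithium, which should add to the neighbouring isopropyl ketone faster than it meets any other electrophile. No reducing metal is present, and protonation of the lithium alkoxide gives 11 directly, so no new compound arises and the route is rejoined at 11.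

Step 11. What may go wrong: proton abstraction at C6 instead of C9, which would give the regioisomeric 9-hydroxy-6-ketone. Fallback: setting out from 14, the O–O bond is reduced with thiourea (MeOH, rt) to 4β,6α,9α,10β-tetrahydroxydauc-7-ene F2. The 9,10-diol is converted into its dibutylstannylene acetal (Bu2SnO, toluene, reflux) and oxidised with NBS (CHCl3, rt), which should oxidise the allylic C9 carbinol and leave the isolated C6 alcohol untouched. This gives 15, where the route is rejoined.

**Further compounds**
F1 | step 3 | (6R,7R)-3,7-dimethyl-6-(3-methylbut-1-en-2-yl)-7-(prop-2-en-1-yl)cyclohept-2-en-1-one (enantiomer of 7) | CC=1CC[C@H](C(=C)C(C)C)[C@@](C)(CC=C)C(=O)C=1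
F0 | step 7 | none | none
F2 | step 11 | 4β,6α,9α,10β-tetrahydroxydauc-7-ene | CC1=C[C@H](O)[C@@H]2[C@](C)(CC[C@@]2(O)C(C)C)[C@@H](O)[C@@H]1O
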